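**Plan**

- Labdane numbering is used: C1–C10 decalin, C11–C16 side chain (C15 ester carbon), C17 formyl carbon, C20 angular methyl. Retrosynthesis: the side chain is cut at C12–C13 (sp3–sp2 coupling) and C17/C12 are traced to a tricyclic δ-lactone C17(=O)–O–C12. Ring B of this lactone is cut at C7=C8 and ring A at C5–C10, giving an open chain; this is cut at C9–C10 (conjugate addition to 5,6-dihydro-2H-pyran-2-one) and C1–C2 (enolate alkylation).
- Forward: the chain is assembled, ring A (C5–C10) and then ring B (C7–C8) are closed in one flask, the lactone is opened and the side chain is attached last.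
- Enabling feature: ring B consists of two three-carbon halves, C5–C6–C7 and C8–C9–C10, joined at C5–C10 and C7–C8. C10 is a methyl-bearing quaternary carbon, so it can be a tertiary radical made from a C10=CH2 alkene. C5=C6–C7HO is an enal (radical acceptor at C5, aldehyde at C7). C8 is α to the C17 carbonyl, so it can carry a phosphonate.
- Stereochemistry: C3 by CBS reduction; C9 by rhodium/(R)-BINAP 1,4-addition; C5 and C10 relayed from C3 in the radical ring closure; C8 by hydrogenation anti to CH3-20; 13Z from a (Z)-vinyl iodide coupled with retention.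

Key step: step 8

Remark: 3,3-dimethylpent-4-en-2-one (1) is taken as a catalogue compound.

**Route**

Step 1
Reactants: 1 3,3-dimethylpent-4-en-2-one; 2 3,3-diethoxyprop-1-ene
Product: 3 (E)-6,6-diethoxy-3,3-dimethylhex-4-en-2-one
Conditions: 2 (4 equiv), second-generation Hoveyda–Grubbs catalyst (3 mol %), CH2Cl2, 40 °C
Reagents that add atoms: none
Why: Olefin cross-metathesis between the non-dimerizing vinyl group of 1 and an excess of the fast-reacting acetal 2 should give the masked enal, the E geometry arising under thermodynamic control.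

Step 2
Reactants: 3 (E)-6,6-diethoxy-3,3-dimethylhex-4-en-2-one; 4 2,3-dibromoprop-1-ene
Product: 6 (E)-2-bromo-9,9-diethoxy-6,6-dimethylnona-1,7-dien-5-one, via lithium enolate 5 (not isolated)
Conditions: LiN(i-Pr)2, THF, −78 °C; then 4, −78 → −30 °C
Reagents that add atoms: none
Why: Kinetic enolate alkylation forms C1–C2; the methyl group is the only enolizable position of 3, and only the allylic bromide of 4 reacts, leaving the vinylic bromide.

Step 3
Reactants: 6 (E)-2-bromo-9,9-diethoxy-6,6-dimethylnona-1,7-dien-5-one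
Product: 7 (5R,7E)-2-bromo-9,9-diethoxy-6,6-dimethylnona-1,7-dien-5-ol
Conditions: (S)-2-methyl-CBS-oxazaborolidine (0.2 equiv), catecholborane, toluene, −78 → −40 °C; NaOH (aq) work-up
Reagents that add atoms: none
Why: Corey–Bakshi–Shibata reduction, in which the quaternary carbon is the large group and the (S)-catalyst should deliver hydride to give the 5R carbinol (labdane C3), while catecholborane at low temperature leaves the alkenes alone.

Step 4
Reactants: 7 (5R,7E)-2-bromo-9,9-diethoxy-6,6-dimethylnona-1,7-dien-5-ol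
Product: 8 {[(5R,7E)-2-bromo-9,9-diethoxy-6,6-dimethylnona-1,7-dien-5-yl]oxy}(tert-butyl)dimethylsilane
Conditions: TBSCl, imidazole, DMAP (cat.), DMF, 50 °C
Reagents that add atoms: tert-butyldimethylsilyl chloride, CC(C)(C)[Si](C)(C)Cl
Why: Silylation under non-Lewis-acidic conditions protects the hindered carbinol without touching the acid-labile acetal.

Step 5
Reactants: 8 {[(5R,7E)-2-bromo-9,9-diethoxy-6,6-dimethylnona-1,7-dien-5-yl]oxy}(tert-butyl)dimethylsilane; 9 5,6-dihydro-2H-pyran-2-one
Product: 12 (4R)-4-[(5R,7E)-5-{[tert-butyl(dimethyl)silyl]oxy}-9,9-diethoxy-6,6-dimethylnona-1,7-dien-2-yl]oxan-2-one, via alkenyllithium 10 (not isolated), via lithium alkenyltrimethoxyborate 11 (not isolated)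
Conditions: t-BuLi (2.1 equiv), Et2O, −78 °C; B(OMe)3, −78 → 0 °C; then 9, Rh(acac)(C2H4)2 (3 mol %), (R)-BINAP, dioxane/H2O (10:1), 100 °C
Reagents that add atoms: none
Why: Bromine–lithium exchange and borate formation are followed by a Hayashi–Miyaura rhodium-catalyzed asymmetric 1,4-addition that forms C9–C10; the (R)-BINAP ligand selects the enantioface of 9 and, by analogy with cyclic enones, should give the 4R lactone (labdane C9).

Step 6
Reactants: 12 (4R)-4-[(5R,7E)-5-{[tert-butyl(dimethyl)silyl]oxy}-9,9-diethoxy-6,6-dimethylnona-1,7-dien-2-yl]oxan-2-one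
Product: 15 diethyl {(4S)-4-[(5R,7E)-5-{[tert-butyl(dimethyl)silyl]oxy}-9,9-diethoxy-6,6-dimethylnona-1,7-dien-2-yl]-2-oxooxan-3-yl}phosphonate (both epimers at the phosphorus-bearing carbon), via lithium enolate 13 (not isolated), via phosphonite 14 (not isolated)
Conditions: LiN(i-Pr)2, THF, −78 °C; ClP(OEt)2, −78 °C → rt; then H2O2 (30% aq), 0 °C
Reagents that add atoms: diethyl chlorophosphite, CCOP(Cl)OCC; hydrogen peroxide, OO
Why: C-phosphinylation of the lactone enolate with a chlorophosphite and oxidation of the phosphonite should give the α-phosphono lactone (a Horner–Wadsworth–Emmons reagent); the new center at C8 is inconsequential because it becomes sp2 in step 8.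

Step 7
Reactants: 15 diethyl {(4S)-4-[(5R,7E)-5-{[tert-butyl(dimethyl)silyl]oxy}-9,9-diethoxy-6,6-dimethylnona-1,7-dien-2-yl]-2-oxooxan-3-yl}phosphonate
Product: 16 diethyl {(4S)-4-[(5R,7E)-5-{[tert-butyl(dimethyl)silyl]oxy}-6,6-dimethyl-9-oxonona-1,7-dien-2-yl]-2-oxooxan-3-yl}phosphonate
Conditions: PPTS (cat.), acetone/H2O (10:1), rt
Reagents that add atoms: water, O
Why: Mild acid hydrolysis of the α,β-unsaturated acetal should release the E-enal while the hindered silyl ether, lactone and phosphonate survive.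

Step 8
Reactants: 16 diethyl {(4S)-4-[(5R,7E)-5-{[tert-butyl(dimethyl)silyl]oxy}-6,6-dimethyl-9-oxonona-1,7-dien-2-yl]-2-oxooxan-3-yl}phosphonate
Product: 18 ent-3β-[(tert-butyldimethylsilyl)oxy]-13,14,15,16-tetranorlabd-7-en-17,12-olide, via ring-A aldehyde 17 (not isolated)
Conditions: Fe(acac)3 (0.3 equiv), PhSiH3 (2.5 equiv), EtOH, 0.01 M, 60 °C; then LiCl, DBU, THF, rt, same flask
Reagents that add atoms: none
Why: An iron hydride formed from Fe(acac)3 and PhSiH3 should transfer a hydrogen atom to the CH2 terminus of the electron-rich 1,1-disubstituted alkene (Markovnikov MHAT), creating the C20 methyl group and a tertiary C10 radical that adds to the enal β-carbon C5; reduction of the resulting α-formyl radical to the enolate and protonation by ethanol leave aldehyde 17, whose C7 carbonyl now lies within reach of C8, so that LiCl/DBU triggers the intramolecular Horner–Wadsworth–Emmons olefination. The closest known reaction types are the iron-hydride reductive olefin–enone coupling (Giese-type radical conjugate addition with radical–polar crossover) and Masamune–Roush olefination with α-phosphono lactones. Ring A closes in the 6-exo-trig mode (C5–C10) and ring B by six-membered carbonyl olefination (C7=C8, hence the C7–C8 σ bond). C5 and C10 are set by the C3 stereocenter through a chair transition state in which the silyloxy group, the enal arm on C5 and the lactone arm on C10 are equatorial and the new methyl is axial, which should give H-5 trans to CH3-20 and CH3-20 cis to the C3 oxygen; C9 is carried in unchanged and C8 becomes sp2. The step needs hydrogen-atom transfer to the isolated alkene instead of the enal and cyclization faster than reduction of the radical, which the polarity match of a nucleophilic tertiary radical with an electron-poor enal, the gem-dimethyl group and high dilution should secure. Premature olefination is excluded because the phosphonate is not ionized until base is added and C7 cannot reach C8 before ring A exists.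

Step 9
Reactants: 18 ent-3β-[(tert-butyldimethylsilyl)oxy]-13,14,15,16-tetranorlabd-7-en-17,12-olide
Product: 19 ent-3β-[(tert-butyldimethylsilyl)oxy]-8αH-13,14,15,16-tetranorlabdan-17,12-olide (cis-fused lactone)
Conditions: H2 (1 atm), Pd/C (10 wt %), EtOAc, rt
Reagents that add atoms: none
Why: Heterogeneous hydrogenation should add H2 syn from the face opposite the axial C20 methyl, which shields its own side of C8, so that H-8 ends cis to H-9 and C17 axial.

Step 10
Reactants: 19 ent-3β-[(tert-butyldimethylsilyl)oxy]-8αH-13,14,15,16-tetranorlabdan-17,12-olide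
Product: 20 ent-3β-[(tert-butyldimethylsilyl)oxy]-12-hydroxy-N-methoxy-N-methyl-8αH-13,14,15,16-tetranorlabdan-17-amide
Conditions: MeNH(OMe), AlMe3, CH2Cl2, 0 °C → rt; Rochelle salt work-up
Reagents that add atoms: N,O-dimethylhydroxylamine, CNOC
Why: Aminolysis of the lactone with the aluminium amide, a weakly basic reagent that should not epimerize C8, differentiates C17 (N-methoxy-N-methyl amide) from C12 (free primary alcohol).

Step 11
Reactants: 20 ent-3β-[(tert-butyldimethylsilyl)oxy]-12-hydroxy-N-methoxy-N-methyl-8αH-13,14,15,16-tetranorlabdan-17-amide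
Product: 21 ent-3β-[(tert-butyldimethylsilyl)oxy]-12-iodo-N-methoxy-N-methyl-8αH-13,14,15,16-tetranorlabdan-17-amide
Conditions: I2, PPh3, imidazole, CH2Cl2, 0 °C
Reagents that add atoms: iodine, II
Why: Appel iodination converts the unhindered primary alcohol into the iodide under neutral conditions.

Step 12
Reactants: 22 methyl but-2-ynoate
Product: 23 methyl (Z)-3-iodobut-2-enoate
Conditions: NaI, AcOH, 115 °C
Reagents that add atoms: sodium iodide, [Na+].[I-]
Why: Conjugate addition of iodide to the ynoate with anti protonation (hydroiodination) should give the Z-β-iodo enoate, with iodine cis to the ester.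

Step 13
Reactants: 21 ent-3β-[(tert-butyldimethylsilyl)oxy]-12-iodo-N-methoxy-N-methyl-8αH-13,14,15,16-tetranorlabdan-17-amide; 23 methyl (Z)-3-iodobut-2-enoate
Product: 25 methyl ent-3β-[(tert-butyldimethylsilyl)oxy]-17-[methoxy(methyl)amino]-17-oxo-8αH-labd-13Z-en-15-oate, via alkylzinc iodide 24 (not isolated)
Conditions: Zn dust (activated), LiCl, THF, 40 °C; then 23, Pd(PPh3)4 (5 mol %), THF, 25 → 45 °C
Reagents that add atoms: none
Why: Zinc insertion gives an amide-tolerant alkylzinc iodide, and Negishi coupling forms C12–C13 with retention of the vinyl iodide geometry, so the chain ends cis to the ester (13Z).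

Step 14
Reactants: 25 methyl ent-3β-[(tert-butyldimethylsilyl)oxy]-17-[methoxy(methyl)amino]-17-oxo-8αH-labd-13Z-en-15-oate
Product: 26 methyl ent-3β-[(tert-butyldimethylsilyl)oxy]-17-oxo-8αH-labd-13Z-en-15-oate
Conditions: Cp2Zr(H)Cl (1.6 equiv), THF, rt
Reagents that add atoms: none
Why: Reduction of the tertiary amide with Cp2Zr(H)Cl stops at the aldehyde after hydrolysis, should spare the conjugated methyl ester, and is neutral enough to leave the axial C8 center unepimerized.

Step 15
Reactants: 26 methyl ent-3β-[(tert-butyldimethylsilyl)oxy]-17-oxo-8αH-labd-13Z-en-15-oate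
Product: 27 methyl ent-3β-hydroxy-17-oxo-8αH-labd-13Z-en-15-oate (target)
Conditions: HF·pyridine, pyridine, THF, 0 °C → rt
Reagents that add atoms: none
Why: Buffered fluoride desilylation frees the C3 hydroxyl under conditions mild enough for the epimerizable axial aldehyde and the Z-enoate.

**Compound list**

In 18–27, H-5, H-8 and H-9 are cis to one another and trans to CH3-20; the C3 oxygen, C17 and the C9 side chain are cis to CH3-20.

1 | 3,3-dimethylpent-4-en-2-one | CC(=O)C(C)(C)C=C | starting material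
2 | 3,3-diethoxyprop-1-ene (acrolein diethyl acetal) | C=CC(OCC)OCC | starting material
3 | (E)-6,6-diethoxy-3,3-dimethylhex-4-en-2-one | CC(=O)C(C)(C)/C=C/C(OCC)OCC | intermediate
4 | 2,3-dibromoprop-1-ene | C=C(Br)CBr | starting material
5 | lithium (E)-6,6-diethoxy-3,3-dimethylhexa-1,4-dien-2-olate (kinetic enolate of 3) | [Li]OC(=C)C(C)(C)/C=C/C(OCC)OCC | intermediate (not isolated)
6 | (E)-2-bromo-9,9-diethoxy-6,6-dimethylnona-1,7-dien-5-one | C=C(Br)CCC(=O)C(C)(C)/C=C/C(OCC)OCC | intermediate
7 | (5R,7E)-2-bromo-9,9-diethoxy-6,6-dimethylnona-1,7-dien-5-ol | C=C(Br)CC[C@@H](O)C(C)(C)/C=C/C(OCC)OCC | intermediate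
8 | {[(5R,7E)-2-bromo-9,9-diethoxy-6,6-dimethylnona-1,7-dien-5-yl]oxy}(tert-butyl)dimethylsilane | C=C(Br)CC[C@@H](O[Si](C)(C)C(C)(C)C)C(C)(C)/C=C/C(OCC)OCC | intermediate
9 | 5,6-dihydro-2H-pyran-2-one | O=C1C=CCCO1 | starting material
10 | alkenyllithium from 8 (Li in place of Br) | [Li]C(=C)CC[C@@H](O[Si](C)(C)C(C)(C)C)C(C)(C)/C=C/C(OCC)OCC | intermediate (not isolated)
11 | lithium trimethoxy(alkenyl)borate from 10 | [Li+].C=C([B-](OC)(OC)OC)CC[C@@H](O[Si](C)(C)C(C)(C)C)C(C)(C)/C=C/C(OCC)OCC | intermediate (not isolated)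
12 | (4R)-4-[(5R,7E)-5-{[tert-butyl(dimethyl)silyl]oxy}-9,9-diethoxy-6,6-dimethylnona-1,7-dien-2-yl]oxan-2-one | C=C(CC[C@@H](O[Si](C)(C)C(C)(C)C)C(C)(C)/C=C/C(OCC)OCC)[C@@H]1CCOC(=O)C1 | intermediate
13 | lithium enolate of lactone 12 | C=C(CC[C@@H](O[Si](C)(C)C(C)(C)C)C(C)(C)/C=C/C(OCC)OCC)[C@@H]1CCOC(O[Li])=C1 | intermediate (not isolated)
14 | diethyl phosphonite of 12 at the lactone α-carbon (both epimers there) | C=C(CC[C@@H](O[Si](C)(C)C(C)(C)C)C(C)(C)/C=C/C(OCC)OCC)[C@@H]1CCOC(=O)C1P(OCC)OCC | intermediate (not isolated)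
15 | diethyl {(4S)-4-[(5R,7E)-5-{[tert-butyl(dimethyl)silyl]oxy}-9,9-diethoxy-6,6-dimethylnona-1,7-dien-2-yl]-2-oxooxan-3-yl}phosphonate (both C3 epimers) | C=C(CC[C@@H](O[Si](C)(C)C(C)(C)C)C(C)(C)/C=C/C(OCC)OCC)[C@@H]1CCOC(=O)C1P(=O)(OCC)OCC | intermediate
16 | diethyl {(4S)-4-[(5R,7E)-5-{[tert-butyl(dimethyl)silyl]oxy}-6,6-dimethyl-9-oxonona-1,7-dien-2-yl]-2-oxooxan-3-yl}phosphonate (both C3 epimers) | C=C(CC[C@@H](O[Si](C)(C)C(C)(C)C)C(C)(C)/C=C/C=O)[C@@H]1CCOC(=O)C1P(=O)(OCC)OCC | intermediate
17 | diethyl {(4S)-4-[(1R,2S,4R)-4-{[tert-butyl(dimethyl)silyl]oxy}-1,3,3-trimethyl-2-(2-oxoethyl)cyclohexyl]-2-oxooxan-3-yl}phosphonate (ring-A aldehyde) | O=CC[C@@H]1C(C)(C)[C@H](O[Si](C)(C)C(C)(C)C)CC[C@@]1(C)[C@@H]2CCOC(=O)C2P(=O)(OCC)OCC | intermediate (not isolated)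
18 | ent-3β-[(tert-butyldimethylsilyl)oxy]-13,14,15,16-tetranorlabd-7-en-17,12-olide | O=C1OCC[C@@H]2C1=CC[C@@H]3C(C)(C)[C@H](O[Si](C)(C)C(C)(C)C)CC[C@@]23C | intermediate
19 | ent-3β-[(tert-butyldimethylsilyl)oxy]-8αH-13,14,15,16-tetranorlabdan-17,12-olide | O=C1OCC[C@@H]2[C@H]1CC[C@@H]3C(C)(C)[C@H](O[Si](C)(C)C(C)(C)C)CC[C@@]23C | intermediate
20 | ent-3β-[(tert-butyldimethylsilyl)oxy]-12-hydroxy-N-methoxy-N-methyl-8αH-13,14,15,16-tetranorlabdan-17-amide | OCC[C@@H]1[C@H](C(=O)N(C)OC)CC[C@@H]2C(C)(C)[C@H](O[Si](C)(C)C(C)(C)C)CC[C@@]12C | intermediate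
21 | ent-3β-[(tert-butyldimethylsilyl)oxy]-12-iodo-N-methoxy-N-methyl-8αH-13,14,15,16-tetranorlabdan-17-amide | ICC[C@@H]1[C@H](C(=O)N(C)OC)CC[C@@H]2C(C)(C)[C@H](O[Si](C)(C)C(C)(C)C)CC[C@@]12C | intermediate
22 | methyl but-2-ynoate | CC#CC(=O)OC | starting material
23 | methyl (Z)-3-iodobut-2-enoate | COC(=O)/C=C(/C)I | intermediate
24 | alkylzinc iodide from 21 (ZnI at C12) | I[Zn]CC[C@@H]1[C@H](C(=O)N(C)OC)CC[C@@H]2C(C)(C)[C@H](O[Si](C)(C)C(C)(C)C)CC[C@@]12C | intermediate (not isolated)
25 | methyl ent-3β-[(tert-butyldimethylsilyl)oxy]-17-[methoxy(methyl)amino]-17-oxo-8αH-labd-13Z-en-15-oate | COC(=O)/C=C(/C)CC[C@@H]1[C@H](C(=O)N(C)OC)CC[C@@H]2C(C)(C)[C@H](O[Si](C)(C)C(C)(C)C)CC[C@@]12C | intermediate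
26 | methyl ent-3β-[(tert-butyldimethylsilyl)oxy]-17-oxo-8αH-labd-13Z-en-15-oate | COC(=O)/C=C(/C)CC[C@@H]1[C@H](C=O)CC[C@@H]2C(C)(C)[C@H](O[Si](C)(C)C(C)(C)C)CC[C@@]12C | intermediate
27 | methyl ent-3β-hydroxy-17-oxo-8αH-labd-13Z-en-15-oate, (3R,5S,8R,9R,10S,13Z) | COC(=O)/C=C(/C)CC[C@@H]1[C@H](C=O)CC[C@@H]2C(C)(C)[C@H](O)CC[C@@]12C | target

**Step count and risks**

Total steps: 15. Longest linear sequence: 14 (steps 1–11 and 13–15; step 12 is a one-step side branch).

1. Step 8. Hydrogen-atom delivery to the tertiary radical, or conjugate reduction of the enal, may outrun the congested 6-exo closure, and the chair preference that sets C5 and C10 may be eroded. The fallback sets out from 15 and comes back at 18. Markovnikov hydrochlorination of the C10=CH2 alkene of 15 (Co(BF4)2·6H2O, salen-type ligand, t-BuOOH (cat.), PhSiH3, TsCl, EtOH) should give the tertiary chloride F1. Acetal hydrolysis as in step 7 gives the chloro enal F2. Slow addition of Bu3SnH/AIBN (benzene, 80 °C) generates the same tertiary radical by chlorine abstraction, with no metal hydride present, and closes ring A to aldehyde 17. This is isolated and cyclized with LiCl/DBU to 18.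

2. Step 5. Transfer of the α-branched alkenyl group from boron to rhodium may be slow, protodeboronation in hot aqueous dioxane may compete, and enantioselectivity may fall. The fallback sets out from 9 (with 3) and comes back at 12; it moves the fragment union from C9–C10 to C1–C2. Rhodium/(R)-BINAP 1,4-addition of commercial isopropenylboronic acid pinacol ester to 9 should give (R)-4-(prop-1-en-2-yl)oxan-2-one F3. Ene-type allylic chlorination (Ca(OCl)2, solid CO2, CH2Cl2/H2O) gives (R)-4-(3-chloroprop-1-en-2-yl)oxan-2-one F4. Alkylation of enolate 5 (from 3 and LiN(i-Pr)2) with F4 (NaI cat., THF, −78 °C) gives the keto lactone F5. CBS reduction as in step 3 gives the hydroxy lactone F6, and silylation as in step 4 gives 12.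

3. Step 1. The vinyl group on the quaternary carbon may be too hindered for productive metathesis while 2 self-metathesizes and the catalyst decomposes. The fallback sets out from 1 and comes back at 3. Ozonolysis (O3, CH2Cl2, −78 °C; Me2S) gives 2,2-dimethyl-3-oxobutanal F7. Wittig reaction at the aldehyde with Ph3P=CHCHO (toluene, 80 °C) gives (E)-4,4-dimethyl-5-oxohex-2-enal F8. Acetalization of the aldehyde (HC(OEt)3, EtOH, PPTS) gives 3.

**Further compounds**

F1 | step 8 | diethyl {(4R)-4-[(5R,7E)-5-{[tert-butyl(dimethyl)silyl]oxy}-2-chloro-9,9-diethoxy-6,6-dimethylnon-7-en-2-yl]-2-oxooxan-3-yl}phosphonate (epimers at the chlorine- and phosphorus-bearing carbons) | CC(Cl)(CC[C@@H](O[Si](C)(C)C(C)(C)C)C(C)(C)/C=C/C(OCC)OCC)[C@@H]1CCOC(=O)C1P(=O)(OCC)OCC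
F2 | step 8 | diethyl {(4R)-4-[(5R,7E)-5-{[tert-butyl(dimethyl)silyl]oxy}-2-chloro-6,6-dimethyl-9-oxonon-7-en-2-yl]-2-oxooxan-3-yl}phosphonate (epimers at the chlorine- and phosphorus-bearing carbons) | CC(Cl)(CC[C@@H](O[Si](C)(C)C(C)(C)C)C(C)(C)/C=C/C=O)[C@@H]1CCOC(=O)C1P(=O)(OCC)OCC
F3 | step 5 | (R)-4-(prop-1-en-2-yl)oxan-2-one | CC(=C)[C@@H]1CCOC(=O)C1
F4 | step 5 | (R)-4-(3-chloroprop-1-en-2-yl)oxan-2-one | ClCC(=C)[C@@H]1CCOC(=O)C1
F5 | step 5 | (4R)-4-[(7E)-9,9-diethoxy-6,6-dimethyl-5-oxonona-1,7-dien-2-yl]oxan-2-one | C=C(CCC(=O)C(C)(C)/C=C/C(OCC)OCC)[C@@H]1CCOC(=O)C1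
F6 | step 5 | (4R)-4-[(5R,7E)-9,9-diethoxy-5-hydroxy-6,6-dimethylnona-1,7-dien-2-yl]oxan-2-one | C=C(CC[C@@H](O)C(C)(C)/C=C/C(OCC)OCC)[C@@H]1CCOC(=O)C1
F7 | step 1 | 2,2-dimethyl-3-oxobutanal | CC(=O)C(C)(C)C=O
F8 | step 1 | (E)-4,4-dimethyl-5-oxohex-2-enal | CC(=O)C(C)(C)/C=C/C=O
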